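## Structural features

The target is a flavone: a 4H-chromen-4-one in which ring A (C4a, C5, C6, C7, C8, C8a) is fused to the pyranone ring C (O1, C2, C3, C4), and ring B is attached to C2 by the single C2–C1' bond. The molecule is flat and has no stereocenter, so nothing stereochemical has to be set; the only geometric elements on the way (an oxime and an enaminone double bond) do not reach the product. Ring A carries oxygen on C5, C6, C7 and C8a (methyl ethers on O5 and O6, a free phenol on O7); ring B carries methyl ethers on O3' and O4' and a free phenol on O5'. The fragile points are the two phenols (easily oxidized), the C5 methyl ether (peri to the C4 carbonyl and the first ether to fall under Lewis or strong protic acid) and the pyranone (opened by strong base). The real difficulty is ring A: C4a must carry the C4 carbon between two oxygenated carbons, and O5/O6 must end as methyl ethers while O7/O8a do not. Late selective methylation cannot deliver this, because the C5 hydroxyl of a flavone is its least reactive and the C7 hydroxyl its most reactive phenol. The key step uses two features: C2–C3–C4 is a 1,3-dioxygenated three-carbon unit that can be stored as an isoxazole (nitrogen in place of the C4 oxygen, ring oxygen on C2), and C4a is flanked by the oxygen-bearing C5 and C8a. A nitrile oxide on C4 is therefore substituted at both ortho positions and resists dimerization, and after unmasking only O8a is ortho to C4, so ring C can close in one sense only.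

## Logic of the disconnections

15 to 12. The O1–C2 bond is cut, the C4 carbonyl is rewritten as C4=N, the nitrogen is tied by an N–O bond to the oxygen on C2, and O7, O8a and O5' receive benzyl groups. Closure of O1–C2 from an ortho-hydroxyaryl 1,3-dicarbonyl is the most dependable way to make ring C, and one reductant can break the N–O bond and all three benzylic C–O bonds. The gain is that a pyranone, two phenols and an enolizable diketone collapse into one non-polar aromatic heterocycle. The forward step must stop the reduction at 13 and run the hydrolysis and cyclodehydration through 14 under acid mild enough for the C5 methyl ether.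

12 to 7 and 10. The C3–C4 bond and the O–C2 bond of the five-membered ring are cut in a retro-(3+2) sense. This divides the molecule at the only carbon–carbon bond that joins the two aryl halves, and it places the dipole (11, formed from 7) on the ring whose substitution protects it. The gain is convergence to two benzaldehyde-derived fragments of similar size. The forward step must give the 3,5- and not the 3,4-substituted ring, and the oxidant must find no free phenol.

7 to 6. The C=N bond is cut to the aldehyde. The gain is small but moves the nitrogen to the last step before coupling. The forward condensation must work on an aldehyde flanked by two alkoxy groups.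

6 to 5. The O8a–benzyl bond is cut. This hydroxyl has to be the last one capped because, while free, it directs the oxygenation of C6 and shields itself from alkylation by its hydrogen bond to the aldehyde. The forward step must force alkylation of that chelated phenol.

5 to 4. The O6–methyl bond is cut. In 4 the O6 hydroxyl is free and the O8a hydroxyl is chelated, so the two can be told apart without protecting groups. The forward step must stop at mono-methylation and keep air away from a hydroquinone.

4 to 2. The C6–O bond is cut. C6 is para to the free O8a hydroxyl of 2, which is the position a persulfate oxidation of a phenol attacks. Formylation of a preformed tetra-oxygenated benzene would have to choose between two almost equivalent positions, so the oxygen is introduced with the aldehyde already in place. The gain is a phloroglucinaldehyde pattern. The forward step must be para-selective and must spare the aldehyde and the benzyl ether.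

2 to 1. The O7–benzyl bond is cut, leading to 1, in which O5 already carries its methyl group. The forward step must alkylate only the non-chelated, more acidic hydroxyl.

10 to 9. The terminal alkyne carbon (the future C3) is removed, which returns the aldehyde whose carbonyl carbon is the future C2. The gain is a one-step link to a benzaldehyde. The forward homologation needs a non-enolizable aldehyde and ethers that tolerate carbonate in methanol, both of which hold.

9 to 8. The O5'–benzyl bond is cut, leading to 8, which has the complete ring B pattern. The benzyl group is chosen to match those on ring A so that all three leave together.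

## Other disconnections considered

Alternative 1: The cut takes out C3 by breaking C2–C3 and C3–C4, so ring C shrinks to the furan ring of the 3-silyloxy-2-arylbenzofuran A2 (taken here as the tert-butyldimethylsilyl enol ether of the racemic 2-arylbenzofuran-3-one A3). In the forward sense, dibromocarbene from CHBr3 and KOtBu would add to the C2=C3 enol ether bond of A2. The dibromocyclopropane would open with loss of bromide and of the silyl group, so that the carbene carbon becomes C3 of the 3-bromoflavone A1. Hydrogenolysis over Pd/C with a buffering base would then remove bromine and both benzyl groups to give 15.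
- In its favour: two carbon–carbon bonds are formed in the key step against one in the chosen plan. There is no regiochemical question, since a carbon is inserted into an existing bond; on this point it is better than the chosen plan. The endgame is one neutral hydrogenolysis without an acid stage, which is also better for the C5 methyl ether than step 9.
- Against it: the C2–H of A3 is benzylic, next to the ketone and next to oxygen, so A3 should enolize to an electron-rich hydroxybenzofuran and autoxidize readily. KOtBu may remove the silyl group of A2 before the carbene arrives. The double bond to be cyclopropanated is tetrasubstituted and part of an aromatic furan.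
- Structure: A3 needs an acyl carbon on C4a between O5 and O8a, the same ring A problem as in 6, plus an O8a–C2 ether bond; a Friedel–Crafts closure onto the unsymmetrical ring A would face two ortho positions.
- Mechanism: carbene addition and cyclopropane opening (the ring expansion known for silyl enol ethers of cyclic ketones) against a closed-shell cycloaddition of a stabilized dipole. Both are metal-free, and neither is clearly superior.
- Step economy: equal after the key step (one operation each), longer before it because A3 is harder to reach than 7.

Alternative 2: The cut is made in ring B, at C1'–C2' and C5'–C6', so ring B is built onto a finished chromone. In the forward sense, the 2-(2-nitrovinyl)chromone A5 and the electron-rich diene A6 would undergo a (4+2) cycloaddition. DBU would then remove nitrous acid, and loss of methanol from the mixed ketal carbon would aromatize the ring to the phenol A4. One hydrogenolysis of the O7 benzyl ether would give 15.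
- In its favour: the O5' phenol emerges free and already distinguished from O3' and O4', so ring B needs no protecting group, which is better than the chosen plan. The polarization of both partners should fix the orientation of the cycloaddition. The endgame is one step, equal to the chosen plan.
- Against it: the step builds the ring that can be bought complete as 8, and leaves the difficult half (ring A with ring C) to conventional chemistry. A5 still needs the same ring A oxygenation work as 6, then a chromone synthesis, oxidation of a C2 methyl group to the aldehyde and a nitroaldol condensation. A6 is a ketene acetal diene with four heteroatom substituents, hydrolytically fragile and not commercial.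
- Mechanism: the nitroalkene of A5 can also react as a heterodiene or as a simple Michael acceptor, and the chromone C2=C3 bond is a second electrophilic site. The aromatization must lose methanol and not silanol, otherwise O5' ends as a methyl ether. The chosen cycloaddition has one reactive pair and one selectivity issue.
- Step economy: clearly longer than the chosen plan.

Alternative 3: The cut removes C4 as carbon monoxide and breaks C4a–C4, C4–C3 and O1–C2, giving the iodophenol A8, CO and the same alkyne 10. In the forward sense, PdCl2(PPh3)2 (divalent palladium, reduced in the flask to zerovalent palladium) would insert into the C–I bond, CO insertion would give an aroylpalladium species, and coupling with 10 in diethylamine followed by amine-assisted 6-endo attack of the phenol would give the flavone A7.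
- In its favour: three bonds, two of them carbon–carbon, are formed in one step, which is better convergence than the chosen plan. No masked carbonyl has to be unveiled. The parent phenol of A8 is symmetric, so its iodination has no regiochemical question; this is better than the chosen plan, which spends a persulfate oxidation on that problem.
- Against it: A7 carries a benzyl group on O5 where 15 has a methyl group, so global debenzylation would give the 5,7,5'-triol and not 15. The correction needs either three further steps (selective removal of the peri O5 benzyl group, methylation of the chelated and least reactive C5 hydroxyl, then hydrogenolysis) or a redesigned iodophenol A9, which would give A10 and then 15 in one hydrogenolysis. A9 loses the symmetry, and its iodination faces the same two-ortho-position problem as any formylation of that ring.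
- Mechanism: the iodide sits between two oxygen substituents on a very electron-rich ring, so oxidative addition and CO insertion should be slow. Carbon-monoxide-free coupling followed by furan closure, and 5-exo instead of 6-endo attack of the phenol on the acylated alkyne, are the expected competing processes. CO gas handling is an added burden; the chosen step needs no metal.
- Step economy: with A9 the sequence could be shorter than the chosen plan if the iodination were selective; with A8 as drawn it is about equal after the repair at O5.

Key step: step 8

Assumption: 1 and 8 are taken as catalogue compounds; positions in all intermediates are referred to by flavone numbering (C2 to C8a, C1' to C6').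

Step 1
Reactants: 1 2,4-dihydroxy-6-methoxybenzaldehyde
Product: 2 4-(benzyloxy)-2-hydroxy-6-methoxybenzaldehyde
Conditions: BnBr (1.05 equiv), NaHCO3, KI (cat.), MeCN, 80 °C
Reagents that add atoms: benzyl bromide, BrCc1ccccc1
Why: Williamson etherification under weak-base control: the C7 hydroxyl (para to the aldehyde, more acidic, not hydrogen-bonded) is alkylated, while the C8a hydroxyl stays locked in its hydrogen bond to the carbonyl and is not deprotonated by NaHCO3.

Step 2
Reactants: 2 4-(benzyloxy)-2-hydroxy-6-methoxybenzaldehyde
Product: 4 4-(benzyloxy)-3,6-dihydroxy-2-methoxybenzaldehyde, via potassium aryl sulfate 3 (not isolated)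
Conditions: K2S2O8 (1.1 equiv), 10% aq NaOH, pyridine, 5–20 °C; then aq HCl, toluene, 85 °C, N2
Reagents that add atoms: potassium peroxodisulfate, [K+].[K+].[O-]S(=O)(=O)OOS(=O)(=O)[O-]
Why: Elbs persulfate oxidation: the phenoxide of 2 attacks a peroxide oxygen through its free para carbon (the future C6) to give aryl sulfate 3, and warm dilute acid cleaves the S–O bond of the sulfate monoester to give hydroquinone 4. The para preference of the reaction fixes the position; aldehyde, methyl ether and benzyl ether should tolerate cold alkaline persulfate and brief warming in dilute acid.

Step 3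
Reactants: 4 4-(benzyloxy)-3,6-dihydroxy-2-methoxybenzaldehyde
Product: 5 4-(benzyloxy)-6-hydroxy-2,3-dimethoxybenzaldehyde
Conditions: MeI (1.05 equiv), K2CO3 (1.1 equiv), acetone, 40 °C, degassed, N2
Reagents that add atoms: iodomethane, CI
Why: Williamson methylation with one equivalent of electrophile: the new C6 hydroxyl is free, whereas the C8a hydroxyl is hydrogen-bonded to the aldehyde and far less nucleophilic, so mono-methylation at O6 should dominate. Exclusion of air keeps the hydroquinone from going to the quinone.

Step 4
Reactants: 5 4-(benzyloxy)-6-hydroxy-2,3-dimethoxybenzaldehyde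
Product: 6 4,6-bis(benzyloxy)-2,3-dimethoxybenzaldehyde
Conditions: BnBr (1.3 equiv), K2CO3, DMF, 60 °C
Reagents that add atoms: benzyl bromide, BrCc1ccccc1
Why: Williamson benzylation of the chelated phenol under more forcing conditions. O8a must be capped because a free phenol para to a methoxy group would be oxidized by PhI(OAc)2 and would add to the nitrile oxide.

Step 5
Reactants: 6 4,6-bis(benzyloxy)-2,3-dimethoxybenzaldehyde
Product: 7 (E)-4,6-bis(benzyloxy)-2,3-dimethoxybenzaldehyde oxime
Conditions: NH2OH·HCl, NaOAc, EtOH–H2O, 70 °C
Reagents that add atoms: hydroxylamine hydrochloride, Cl.NO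
Why: Oxime condensation; the E isomer (hydroxyl anti to the crowded aryl group) is the thermodynamic product, and the geometry is lost in the next step in any case.

Step 6
Reactants: 8 3-hydroxy-4,5-dimethoxybenzaldehyde
Product: 9 3-(benzyloxy)-4,5-dimethoxybenzaldehyde
Conditions: BnBr (1.1 equiv), K2CO3, DMF, 25–50 °C
Reagents that add atoms: benzyl bromide, BrCc1ccccc1
Why: Williamson etherification of the only phenol; the benzyl group matches those on ring A so that all three fall in the same hydrogenolysis.

Step 7
Reactants: 9 3-(benzyloxy)-4,5-dimethoxybenzaldehyde
Product: 10 1-(benzyloxy)-5-ethynyl-2,3-dimethoxybenzene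
Conditions: dimethyl (1-diazo-2-oxopropyl)phosphonate (1.3 equiv), K2CO3, MeOH, 0 °C to rt
Reagents that add atoms: dimethyl (1-diazo-2-oxopropyl)phosphonate, CC(=O)C(=[N+]=[N-])P(=O)(OC)OC
Why: Seyferth–Gilbert homologation in the Ohira–Bestmann variant: methoxide removes the acetyl group to give the dimethyl (diazomethyl)phosphonate anion, a Horner–Wadsworth–Emmons-type olefination gives a diazoalkene, and loss of N2 with 1,2-hydrogen shift of the alkylidene carbene gives the terminal alkyne. The aldehyde is non-enolizable and carbonate in methanol leaves the ethers untouched.

Step 8
Reactants: 7 (E)-4,6-bis(benzyloxy)-2,3-dimethoxybenzaldehyde oxime; 10 1-(benzyloxy)-5-ethynyl-2,3-dimethoxybenzene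
Product: 12 3-[4,6-bis(benzyloxy)-2,3-dimethoxyphenyl]-5-[3-(benzyloxy)-4,5-dimethoxyphenyl]-1,2-oxazole, via nitrile oxide 11 (not isolated)
Conditions: 10 (1.2 equiv), PhI(OAc)2 (1.2 equiv), TFA (10 mol %), MeOH–CH2Cl2, 0 °C to rt; then solvent switch to toluene, 80 °C
Reagents that add atoms: none
Why: PhI(OAc)2 exchanges one acetate for the oxime oxygen and the O-iodane fragments with loss of iodobenzene and acetic acid, a two-electron dehydrogenation of the aldoxime by trivalent iodine that gives nitrile oxide 11. Because C4a of 11 is flanked by the O5 methyl ether and the O8a benzyl ether, dimerization to the furoxan is sterically blocked, so 11 can accumulate and then be heated with 10. Ring formation is a concerted, asynchronous Huisgen 1,3-dipolar (3+2) cycloaddition, a thermally allowed six-electron suprafacial process in which the C4–C3 bond and the O–C2 bond form in one event; this is the only ring closed, no Baldwin class applies, and no stereocenter is created. The closest known reaction type is the cycloaddition of aryl nitrile oxides with terminal arylacetylenes to 3,5-diarylisoxazoles. The selectivity needed is regiochemical (3,5- against 3,4-diaryl): the hindered dipole carbon bonds to the unsubstituted alkyne CH, which also carries the larger HOMO coefficient of the electron-rich arylacetylene, so steric and frontier-orbital effects both place the dipole oxygen on C2. Chemoselectivity rests on the absence of free phenols: the oxidant finds only the oxime, and the product is an aromatic, non-enolizable heterocycle that should be stable to the conditions.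

Step 9
Reactants: 12 3-[4,6-bis(benzyloxy)-2,3-dimethoxyphenyl]-5-[3-(benzyloxy)-4,5-dimethoxyphenyl]-1,2-oxazole
Product: 15 7-hydroxy-2-(3-hydroxy-4,5-dimethoxyphenyl)-5,6-dimethoxy-4H-chromen-4-one, via enaminone 13 (not isolated), via 1,3-diketone 14 (not isolated)
Conditions: H2 (1 atm), 10% Pd/C, EtOAc–MeOH, rt; filter; then 2 M aq HCl–MeOH, 60 °C
Reagents that add atoms: water, O
Why: Hydrogenolysis breaks the weak N–O bond and the three benzylic C–O bonds to give the vinylogous amide 13, which should not be reduced further; dilute acid hydrolyses its C4–N bond to the 1,3-diketone 14 (the C4 oxygen comes from water). The only ortho hydroxyl of 14 (O8a) adds to the C2 carbonyl (6-exo-trig) and the hemiketal dehydrates, the classical cyclodehydration of an ortho-hydroxydibenzoylmethane; dilute acid and moderate temperature spare the C5 methyl ether.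

Compound list

1 | 2,4-dihydroxy-6-methoxybenzaldehyde | COc1cc(O)cc(O)c1C=O | starting material
2 | 4-(benzyloxy)-2-hydroxy-6-methoxybenzaldehyde | COc1cc(OCc2ccccc2)cc(O)c1C=O | intermediate
3 | potassium 6-(benzyloxy)-3-formyl-4-hydroxy-2-methoxyphenyl sulfate | [K+].[O-]S(=O)(=O)Oc1c(OC)c(C=O)c(O)cc1OCc1ccccc1 | intermediate (not isolated)
4 | 4-(benzyloxy)-3,6-dihydroxy-2-methoxybenzaldehyde | COc1c(O)c(OCc2ccccc2)cc(O)c1C=O | intermediate
5 | 4-(benzyloxy)-6-hydroxy-2,3-dimethoxybenzaldehyde | COc1c(OC)c(OCc2ccccc2)cc(O)c1C=O | intermediate
6 | 4,6-bis(benzyloxy)-2,3-dimethoxybenzaldehyde | COc1c(OC)c(OCc2ccccc2)cc(OCc2ccccc2)c1C=O | intermediate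
7 | (E)-4,6-bis(benzyloxy)-2,3-dimethoxybenzaldehyde oxime | O/N=C/c1c(OCc2ccccc2)cc(OCc2ccccc2)c(OC)c1OC | intermediate
8 | 3-hydroxy-4,5-dimethoxybenzaldehyde | COc1cc(C=O)cc(O)c1OC | starting material
9 | 3-(benzyloxy)-4,5-dimethoxybenzaldehyde | COc1cc(C=O)cc(OCc2ccccc2)c1OC | intermediate
10 | 1-(benzyloxy)-5-ethynyl-2,3-dimethoxybenzene | C#Cc1cc(OC)c(OC)c(OCc2ccccc2)c1 | intermediate
11 | 4,6-bis(benzyloxy)-2,3-dimethoxybenzonitrile oxide | [O-][N+]#Cc1c(OCc2ccccc2)cc(OCc2ccccc2)c(OC)c1OC | intermediate (not isolated)
12 | 3-[4,6-bis(benzyloxy)-2,3-dimethoxyphenyl]-5-[3-(benzyloxy)-4,5-dimethoxyphenyl]-1,2-oxazole | COc1cc(-c2cc(-c3c(OCc4ccccc4)cc(OCc4ccccc4)c(OC)c3OC)no2)cc(OCc2ccccc2)c1OC | intermediate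
13 | (Z)-3-amino-3-(4,6-dihydroxy-2,3-dimethoxyphenyl)-1-(3-hydroxy-4,5-dimethoxyphenyl)prop-2-en-1-one | N/C(=C\C(=O)c1cc(O)c(OC)c(OC)c1)c1c(O)cc(O)c(OC)c1OC | intermediate (not isolated)
14 | 1-(4,6-dihydroxy-2,3-dimethoxyphenyl)-3-(3-hydroxy-4,5-dimethoxyphenyl)propane-1,3-dione | O=C(CC(=O)c1cc(O)c(OC)c(OC)c1)c1c(O)cc(O)c(OC)c1OC | intermediate (not isolated)
15 | 7-hydroxy-2-(3-hydroxy-4,5-dimethoxyphenyl)-5,6-dimethoxy-4H-chromen-4-one (7,5'-dihydroxy-5,6,3',4'-tetramethoxyflavone) | COc1cc(-c2cc(=O)c3c(OC)c(OC)c(O)cc3o2)cc(O)c1OC | target

Total step count: 9 (steps 1–5 make the ring A oxime, steps 6–7 the ring B alkyne, step 8 joins them, step 9 unmasks the flavone). Longest linear sequence: 7 steps (1, 2, 3, 4, 5, 8, 9).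

Least certain steps

Step 8 (key step). Both ortho positions of the dipole are substituted, so the cycloaddition may be slow. During prolonged heating the nitrile oxide may then be consumed by addition of methanol or acetic acid or by rearrangement to the isocyanate, and the electron-rich alkoxyarenes may be partly oxidized by the trivalent iodine reagent. Erosion of regioselectivity is less likely. The fallback avoids the dipole altogether; it sets out from 6 and 10 and comes back to the route at 15. Deprotonation of 10 with n-BuLi (THF, −78 °C) and addition to 6 would give the racemic propargylic alcohol F1. Oxidation with MnO2 in CH2Cl2 would give the ynone F2, and conjugate addition of Et2NH in EtOH would give the diethylamino enone F3, which already holds the C3–C4 bond and a leaving group on C2. Hydrogenolysis (H2, Pd/C) would remove the three benzyl groups to give the triphenol enaminone F4. Warming F4 in dilute aqueous HCl–MeOH would let O8a add to C2 and expel diethylamine, giving 15.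

Step 2. Persulfate oxidations typically suffer from incomplete conversion and from radical over-oxidation of the phenoxide to dark polymeric material; here the benzyl ether is also poorly soluble in aqueous alkali and the aldehyde may be oxidized. Unchanged 2 can be recovered before the hydrolysis stage, but throughput may be low. The fallback replaces the oxygenation by a formylation of a ring that already has all four oxygens; it sets out from 9 and comes back at 5. Baeyer–Villiger oxidation of 9 with mCPBA in CH2Cl2 would give the aryl formate F5, and methanolysis (K2CO3, MeOH) would give 3-(benzyloxy)-4,5-dimethoxyphenol F6. Ortho-formylation of F6 (MgCl2, Et3N, paraformaldehyde, MeCN, reflux) at the position between the hydroxyl and the methoxy group would give 5. The two ortho positions of F6 are electronically similar, so the site selectivity is not secured and a regioisomer would have to be separated; this is the reason it is a fallback and not the main route.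

Step 9. On palladium the N–O bond of a 3,5-diarylisoxazole may be cleaved more slowly than the benzyl ethers, and the liberated amine may inhibit the catalyst, so polar partly reduced mixtures could form. In the acid stage the C5 methyl ether may be lost, or the closure may stall at the imine stage. The fallback separates the two reductive events; it sets out from 12 and comes back at 14. Mo(CO)6 (zerovalent molybdenum) in MeCN–H2O at 80 °C would cleave only the N–O bond to give the tribenzyl enaminone F7. Hydrolysis with aqueous oxalic acid in THF would give the tribenzyl 1,3-diketone F8, which can be purified as a non-polar compound. Hydrogenolysis of F8 (H2, Pd/C, EtOAc) would then give 14, which closes to 15 under the acid conditions of step 9 or with a trace of acid in warm AcOH.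

Step 3. Hydroquinone 4 may be oxidized by air to the quinone under basic conditions, and some methylation of the chelated hydroxyl (double alkylation) may erode the site selectivity. The fallback lets the sulfate group act as the protecting group for O6; it sets out from 2 and comes back at 6. The Elbs oxidation would be run as in step 2 up to sulfate 3, and the remaining phenoxide benzylated in the same alkaline mixture (BnBr, Bu4NBr, CH2Cl2–water) to give the benzylated aryl sulfate F9. Acid hydrolysis (aq HCl, 85 °C) would give the monophenol F10, whose single hydroxyl is methylated (MeI, K2CO3, DMF) to give 6. No hydroquinone is formed and no selectivity is required.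

## Further compounds

F1 | step 8 | 1-[4,6-bis(benzyloxy)-2,3-dimethoxyphenyl]-3-[3-(benzyloxy)-4,5-dimethoxyphenyl]prop-2-yn-1-ol (racemic) | OC(C#Cc1cc(OC)c(OC)c(OCc2ccccc2)c1)c1c(OCc2ccccc2)cc(OCc2ccccc2)c(OC)c1OC
F2 | step 8 | 1-[4,6-bis(benzyloxy)-2,3-dimethoxyphenyl]-3-[3-(benzyloxy)-4,5-dimethoxyphenyl]prop-2-yn-1-one | O=C(C#Cc1cc(OC)c(OC)c(OCc2ccccc2)c1)c1c(OCc2ccccc2)cc(OCc2ccccc2)c(OC)c1OC
F3 | step 8 | (E)-1-[4,6-bis(benzyloxy)-2,3-dimethoxyphenyl]-3-[3-(benzyloxy)-4,5-dimethoxyphenyl]-3-(diethylamino)prop-2-en-1-one | CCN(CC)/C(=C/C(=O)c1c(OCc2ccccc2)cc(OCc2ccccc2)c(OC)c1OC)c1cc(OC)c(OC)c(OCc2ccccc2)c1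
F4 | step 8 | (E)-3-(diethylamino)-1-(4,6-dihydroxy-2,3-dimethoxyphenyl)-3-(3-hydroxy-4,5-dimethoxyphenyl)prop-2-en-1-one | CCN(CC)/C(=C/C(=O)c1c(O)cc(O)c(OC)c1OC)c1cc(OC)c(OC)c(O)c1
F5 | step 2 | 3-(benzyloxy)-4,5-dimethoxyphenyl formate | O=COc1cc(OC)c(OC)c(OCc2ccccc2)c1
F6 | step 2 | 3-(benzyloxy)-4,5-dimethoxyphenol | Oc1cc(OC)c(OC)c(OCc2ccccc2)c1
F7 | step 9 | (Z)-3-amino-3-[4,6-bis(benzyloxy)-2,3-dimethoxyphenyl]-1-[3-(benzyloxy)-4,5-dimethoxyphenyl]prop-2-en-1-one | N/C(=C\C(=O)c1cc(OC)c(OC)c(OCc2ccccc2)c1)c1c(OCc2ccccc2)cc(OCc2ccccc2)c(OC)c1OC
F8 | step 9 | 1-[4,6-bis(benzyloxy)-2,3-dimethoxyphenyl]-3-[3-(benzyloxy)-4,5-dimethoxyphenyl]propane-1,3-dione | O=C(CC(=O)c1cc(OC)c(OC)c(OCc2ccccc2)c1)c1c(OCc2ccccc2)cc(OCc2ccccc2)c(OC)c1OC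
F9 | step 3 | potassium 4,6-bis(benzyloxy)-3-formyl-2-methoxyphenyl sulfate | [K+].[O-]S(=O)(=O)Oc1c(OC)c(C=O)c(OCc2ccccc2)cc1OCc1ccccc1
F10 | step 3 | 4,6-bis(benzyloxy)-3-hydroxy-2-methoxybenzaldehyde | O=Cc1c(OCc2ccccc2)cc(OCc2ccccc2)c(O)c1OC
A1 | alternative 1 | 7-(benzyloxy)-2-[3-(benzyloxy)-4,5-dimethoxyphenyl]-3-bromo-5,6-dimethoxy-4H-chromen-4-one | COc1cc(-c2oc3cc(OCc4ccccc4)c(OC)c(OC)c3c(=O)c2Br)cc(OCc2ccccc2)c1OC
A2 | alternative 1 | {6-(benzyloxy)-2-[3-(benzyloxy)-4,5-dimethoxyphenyl]-4,5-dimethoxy-1-benzofuran-3-yl}oxy(tert-butyl)dimethylsilane | COc1cc(-c2oc3cc(OCc4ccccc4)c(OC)c(OC)c3c2O[Si](C)(C)C(C)(C)C)cc(OCc2ccccc2)c1OC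
A3 | alternative 1 | 6-(benzyloxy)-2-[3-(benzyloxy)-4,5-dimethoxyphenyl]-4,5-dimethoxy-1-benzofuran-3(2H)-one (racemic) | COc1cc(C2Oc3cc(OCc4ccccc4)c(OC)c(OC)c3C2=O)cc(OCc2ccccc2)c1OC
A4 | alternative 2 | 7-(benzyloxy)-2-(3-hydroxy-4,5-dimethoxyphenyl)-5,6-dimethoxy-4H-chromen-4-one | COc1cc(-c2cc(=O)c3c(OC)c(OC)c(OCc4ccccc4)cc3o2)cc(O)c1OC
A5 | alternative 2 | 7-(benzyloxy)-5,6-dimethoxy-2-[(E)-2-nitroethenyl]-4H-chromen-4-one | COc1c(OC)c(OCc2ccccc2)cc2oc(/C=C/[N+](=O)[O-])cc(=O)c12
A6 | alternative 2 | 1,2,3-trimethoxy-1-(trimethylsilyloxy)buta-1,3-diene (C1=C2 geometry undefined) | C=C(OC)C(OC)=C(OC)O[Si](C)(C)C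
A7 | alternative 3 | 5,7-bis(benzyloxy)-2-[3-(benzyloxy)-4,5-dimethoxyphenyl]-6-methoxy-4H-chromen-4-one | COc1cc(-c2cc(=O)c3c(OCc4ccccc4)c(OC)c(OCc4ccccc4)cc3o2)cc(OCc2ccccc2)c1OC
A8 | alternative 3 | 3,5-bis(benzyloxy)-2-iodo-4-methoxyphenol | COc1c(OCc2ccccc2)cc(O)c(I)c1OCc1ccccc1
A9 | alternative 3 | 5-(benzyloxy)-2-iodo-3,4-dimethoxyphenol | COc1c(OCc2ccccc2)cc(O)c(I)c1OC
A10 | alternative 3 | 7-(benzyloxy)-2-[3-(benzyloxy)-4,5-dimethoxyphenyl]-5,6-dimethoxy-4H-chromen-4-one | COc1cc(-c2cc(=O)c3c(OC)c(OC)c(OCc4ccccc4)cc3o2)cc(OCc2ccccc2)c1OC
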